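**Retrosynthetic overview**

- Late stage: the vanillate is put on O6 by acylation, C9–OH comes from 1,2-reduction of a C7=C8–C9=O enone, and C6–OH from hydroxyl-directed reduction of a C6 ketone. Both carbonyls and the C7=C8 alkene are drawn from one cyclohepta-1,4-diene (C5=C6, C8=C9–B).
- Key disconnection: the seven-membered ring (C1, C5–C10) is cut at C6–C7 and C1–C10 into a cyclopentenyl carbene (C6 on C5=C1) and 2-boryl-3-methylbuta-1,3-diene (C7–C10). Cyclopropanation of C7=C8 makes a temporary C6–C8 bond; the Cope rearrangement of the cis-divinylcyclopropane breaks it again while it forms C1–C10 and the quaternary C1.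
- Enabling feature: C6 and C9 are both oxygenated and 1,4-related, and C5 is a ring-fusion CH, so C5=C6 and C8=C9 can be alkenes flanking the C7 methylene. That is exactly the 1,4-diene a divinylcyclopropane rearrangement leaves; the tertiary carbinol C4 next to C5 differentiates the faces.
- Ring order: five-membered ring first (ozonolysis/aldol ring contraction of (S)-terpinen-4-ol, which supplies C4 with its isopropyl and hydroxyl groups), seven-membered ring second (key step).

Key step: step 6

Remark on numbering: daucane numbering is used for all bicyclic compounds (C1 quaternary carbon with its methyl, C2 and C3 methylenes, C4 carbinol carbon with the isopropyl group, C5 ring-fusion CH, C6 to C10 the remaining ring carbons, methyl on C8); β is the face of the C1 methyl group, α the opposite face.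

Assumption: (S)-(+)-terpinen-4-ol is bought as the single enantiomer; its carbinol carbon becomes C4 of the target.

**Step 1**
Reactants: 1 (S)-(+)-terpinen-4-ol
Product: 2 tert-butyl(dimethyl){[(1S)-4-methyl-1-(propan-2-yl)cyclohex-3-en-1-yl]oxy}silane
Conditions: TBSOTf, 2,6-lutidine, CH2Cl2, 0 °C → rt
Reagents that add atoms: tert-butyldimethylsilyl trifluoromethanesulfonate, CC(C)(C)[Si](C)(C)OS(=O)(=O)C(F)(F)F
Why: Silylation of a tertiary alcohol with a silyl triflate and a hindered pyridine base is routine and leaves the stereocentre untouched; the bulky ether is needed to screen the β-face in step 6 and to keep the β-oxygen from eliminating in step 3.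

**Step 2**
Reactants: 2 tert-butyl(dimethyl){[(1S)-4-methyl-1-(propan-2-yl)cyclohex-3-en-1-yl]oxy}silane
Product: 4 (3S)-3-[(tert-butyldimethylsilyl)oxy]-6-oxo-3-(propan-2-yl)heptanal, via secondary ozonide 3 (not isolated)
Conditions: O3, CH2Cl2, −78 °C; then Me2S, −78 °C → rt
Reagents that add atoms: ozone, [O-][O+]=O
Why: Ozonolysis with reductive work-up cleaves the only alkene to the methyl ketone and the aldehyde without touching the silyl ether or the stereocentre.

**Step 3**
Reactants: 4 (3S)-3-[(tert-butyldimethylsilyl)oxy]-6-oxo-3-(propan-2-yl)heptanal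
Product: 5 (5R)-5-[(tert-butyldimethylsilyl)oxy]-2-methyl-5-(propan-2-yl)cyclopent-1-ene-1-carbaldehyde
Conditions: Bn2NH·CF3CO2H (0.2 equiv), toluene, 50 °C
Reagents that add atoms: none
Why: Intramolecular aldol condensation through the aldehyde enamine (5-exo-trig attack of the aldehyde α-carbon on the methyl ketone, then dehydration) is the standard ring contraction of ozonised 1-methylcyclohexenes to 2-methylcyclopent-1-ene-1-carbaldehydes; the mild ammonium salt should keep the β-silyloxy group from eliminating, and no new stereocentre is formed.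

**Step 4**
Reactants: 5 (5R)-5-[(tert-butyldimethylsilyl)oxy]-2-methyl-5-(propan-2-yl)cyclopent-1-ene-1-carbaldehyde
Product: 6 (E)-N-sulfonylhydrazone of 5 with 2-(trifluoromethyl)benzenesulfonohydrazide
Conditions: 2-(trifluoromethyl)benzenesulfonohydrazide, MeOH, rt → 40 °C
Reagents that add atoms: 2-(trifluoromethyl)benzenesulfonohydrazide, NNS(=O)(=O)c1ccccc1C(F)(F)F
Why: Condensation of the aldehyde with a sulfonyl hydrazide gives a bench-stable N-sulfonylhydrazone that releases the diazoalkene with base at low temperature (Bamford–Stevens reaction) in step 6.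

**Step 5**
Reactants: 7 4,4,5,5-tetramethyl-2-(prop-1-yn-1-yl)-1,3,2-dioxaborolane; 8 ethylene
Product: 9 4,4,5,5-tetramethyl-2-(3-methylbuta-1,3-dien-2-yl)-1,3,2-dioxaborolane
Conditions: second-generation Grubbs catalyst RuCl2(H2IMes)(PCy3)(=CHPh) (5 mol %), ethylene (1 atm), toluene, 60 °C
Reagents that add atoms: none
Why: Enyne cross-metathesis of an internal alkyne with ethylene delivers the 2,3-disubstituted buta-1,3-diene and tolerates the pinacol boronate.

**Step 6**
Reactants: 6 (E)-N-sulfonylhydrazone of 5; 9 4,4,5,5-tetramethyl-2-(3-methylbuta-1,3-dien-2-yl)-1,3,2-dioxaborolane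
Product: 12 (1R,4R)-4-[(tert-butyldimethylsilyl)oxy]-9-(4,4,5,5-tetramethyl-1,3,2-dioxaborolan-2-yl)dauca-5,8-diene, via diazoalkene 10 (not isolated), via cis-divinylcyclopropane 11 (not isolated)
Conditions: NaH (2 equiv), Rh2(OAc)4 (2 mol %), 9 (3 equiv), CH2Cl2, 0 → 40 °C; then solvent exchange to toluene, 110 °C
Reagents that add atoms: none
Why: Base-induced Bamford–Stevens fragmentation of 6 gives diazoalkene 10, which Rh2(OAc)4 turns into a rhodium vinylcarbene; this electrophile should attack the CH2 terminus of the methyl-substituted alkene of 9 and close the cyclopropane C6–C7–C8 (11), and on heating 11 should undergo a Cope rearrangement that breaks the temporary C6–C8 bond and forms C1–C10. The closest known reaction type is the tandem cyclopropanation/Cope rearrangement (formal (4+3) cycloaddition) of rhodium vinylcarbenes with 1,3-dienes, run here with a donor-type carbene released from a sulfonylhydrazone. The seven-membered ring closes in the sigmatropic step, a 3,3-shift through a boat in which C1 and C10 lie over the three-membered ring. The only new stereocentre that survives is the quaternary C1: the cyclopentene fixes the geometry of the C5=C1 terminus (methyl outside, C2 in the ring), so its configuration depends only on the face that carries the cyclopropane, and the silyloxy group on C4, expected to sit over the β-face (gauche to C3 and C5, anti to the isopropyl group), should send the diene and then C10 to the α-face, trans to the C4 oxygen. The step needs site selectivity between the two alkenes of 9 (the methyl group activates C7=C8, the boryl group deactivates C9=C10 and would place developing charge next to boron), convergence of cis and trans cyclopropanes (at 110 °C the doubly allylic C6–C8 bond should open and reclose so that trans isomers also drain through the boat) and the facial selectivity above, which rests on the C4 stereocentre from terpinen-4-ol.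

**Step 7**
Reactants: 12 (1R,4R)-4-[(tert-butyldimethylsilyl)oxy]-9-(pinacolboryl)dauca-5,8-diene
Product: 14 (1R,4R)-4-[(tert-butyldimethylsilyl)oxy]-6-hydroxydaucan-9-one (mixture of epimers at C5, C6 and C8), via alkylborane 13 (not isolated)
Conditions: BH3·THF, THF, 0 °C → rt; then NaBO3·4H2O, H2O, rt
Reagents that add atoms: sodium perborate tetrahydrate, [Na+].[O-]B1OO1.O.O.O.O
Why: Hydroboration–oxidation: borane should add to the trisubstituted C5=C6 alkene with boron on the less substituted C6 while the tetrasubstituted alkenylboronate is too hindered to react, and perborate then oxidises both carbon–boron bonds (C6–OH, and the C9 enol that tautomerises to the ketone); the configurations at C5, C6 and C8 are left open because all three are erased or reset in step 8.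

**Step 8**
Reactants: 14 (1R,4R)-4-[(tert-butyldimethylsilyl)oxy]-6-hydroxydaucan-9-one
Product: 16 (1R,4R,5R)-4-[(tert-butyldimethylsilyl)oxy]dauc-7-ene-6,9-dione (5αH, trans-fused), via 1,4-diketone 15 (not isolated)
Conditions: 2-iodoxybenzoic acid (IBX, 4 equiv), DMSO, 75 °C
Reagents that add atoms: none
Why: IBX oxidation of the C6 carbinol is followed by IBX dehydrogenation of the 1,4-diketone across C7–C8, the only α,β pair that carries hydrogen on both carbons; C5, now the acidic α-position of a vinylogous 1,3-dicarbonyl system, should equilibrate to the trans-fused ketone in which C6 stands trans to the isopropyl group on C4.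

**Step 9**
Reactants: 16 (1R,4R,5R)-4-[(tert-butyldimethylsilyl)oxy]dauc-7-ene-6,9-dione
Product: 17 (1R,4R,5R)-4-hydroxydauc-7-ene-6,9-dione
Conditions: HF·pyridine, pyridine, THF, 0 °C → rt
Reagents that add atoms: none
Why: Fluoride cleavage of the tertiary silyl ether under buffered, non-basic conditions avoids alkoxide formation and with it retro-aldol opening or oxa-Michael addition to the ene-dione.

**Step 10**
Reactants: 17 (1R,4R,5R)-4-hydroxydauc-7-ene-6,9-dione
Product: 18 (1R,4R,5S,6S)-4,6-dihydroxydauc-7-en-9-one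
Conditions: Me4NBH(OAc)3, MeCN/AcOH, −25 °C
Reagents that add atoms: none
Why: Evans–Saksena reduction: the triacetoxyborohydride binds the C4 hydroxyl and delivers hydride within a six-membered transition state to the β-face of the neighbouring C6 carbonyl, which sets the 6α-hydroxyl (1,3-anti to the C4 oxygen, 6S), while the C9 ketone has no hydroxyl in reach and should stay untouched.

**Step 11**
Reactants: 18 (1R,4R,5S,6S)-4,6-dihydroxydauc-7-en-9-one; 19 4-acetoxy-3-methoxybenzoic acid
Product: 21 (1R,4R,5S,6S)-4-hydroxy-9-oxodauc-7-en-6-yl 4-acetoxy-3-methoxybenzoate, via O-acylisourea 20 (not isolated)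
Conditions: EDC·HCl, DMAP, CH2Cl2, rt
Reagents that add atoms: none
Why: Steglich esterification acylates the secondary allylic C6 hydroxyl only, since the tertiary C4 hydroxyl is inert under carbodiimide conditions, and the acetate keeps the phenol of the acid from competing.

**Step 12**
Reactants: 21 (1R,4R,5S,6S)-4-hydroxy-9-oxodauc-7-en-6-yl 4-acetoxy-3-methoxybenzoate
Product: 23 (1R,4R,5S,6S,9R)-4,9-dihydroxydauc-7-en-6-yl 4-hydroxy-3-methoxybenzoate, via aryl acetate 22 (not isolated)
Conditions: NaBH4, CeCl3·7H2O, MeOH, −40 °C; then K2CO3 (1.5 equiv), 0 °C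
Reagents that add atoms: none
Why: Luche reduction gives 1,2-reduction of the enone, and hydride should enter the C9 carbonyl from the α-face, away from the angular C1 methyl that stands 1,3 to it, to set the 9β-hydroxyl (9R); carbonate-promoted methanolysis then removes the aryl acetate far faster than the hindered benzoate-type ester.

**Compound list**

1 | (S)-(+)-terpinen-4-ol, (1S)-4-methyl-1-(propan-2-yl)cyclohex-3-en-1-ol | CC1=CC[C@](O)(C(C)C)CC1 | starting material
2 | tert-butyl(dimethyl){[(1S)-4-methyl-1-(propan-2-yl)cyclohex-3-en-1-yl]oxy}silane | CC1=CC[C@](O[Si](C)(C)C(C)(C)C)(C(C)C)CC1 | intermediate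
3 | secondary ozonide of 2 (1,2,4-trioxolane across the former alkene carbons, mixture at these two carbons) | CC12CC[C@@](O[Si](C)(C)C(C)(C)C)(C(C)C)CC(OO1)O2 | intermediate
4 | (3S)-3-[(tert-butyldimethylsilyl)oxy]-6-oxo-3-(propan-2-yl)heptanal | CC(=O)CC[C@@](O[Si](C)(C)C(C)(C)C)(C(C)C)CC=O | intermediate
5 | (5R)-5-[(tert-butyldimethylsilyl)oxy]-2-methyl-5-(propan-2-yl)cyclopent-1-ene-1-carbaldehyde | CC1=C(C=O)[C@](O[Si](C)(C)C(C)(C)C)(C(C)C)CC1 | intermediate
6 | (E)-N'-({(5R)-5-[(tert-butyldimethylsilyl)oxy]-2-methyl-5-(propan-2-yl)cyclopent-1-en-1-yl}methylidene)-2-(trifluoromethyl)benzenesulfonohydrazide | CC1=C(/C=N/NS(=O)(=O)c2ccccc2C(F)(F)F)[C@](O[Si](C)(C)C(C)(C)C)(C(C)C)CC1 | intermediate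
7 | 4,4,5,5-tetramethyl-2-(prop-1-yn-1-yl)-1,3,2-dioxaborolane | CC#CB1OC(C)(C)C(C)(C)O1 | starting material
8 | ethylene | C=C | starting material
9 | 4,4,5,5-tetramethyl-2-(3-methylbuta-1,3-dien-2-yl)-1,3,2-dioxaborolane | CC(=C)C(=C)B1OC(C)(C)C(C)(C)O1 | intermediate
10 | tert-butyl{[(1R)-2-(diazomethyl)-3-methyl-1-(propan-2-yl)cyclopent-2-en-1-yl]oxy}dimethylsilane | CC1=C(C=[N+]=[N-])[C@](O[Si](C)(C)C(C)(C)C)(C(C)C)CC1 | intermediate
11 | cis-divinylcyclopropane: tert-butyl{[(1R)-3-methyl-2-{(1R,2S)-2-methyl-2-[1-(pinacolboryl)ethenyl]cyclopropyl}-1-(propan-2-yl)cyclopent-2-en-1-yl]oxy}dimethylsilane (cyclopentenyl and borylvinyl groups cis) | CC1=C([C@@H]2C[C@]2(C)C(=C)B3OC(C)(C)C(C)(C)O3)[C@](O[Si](C)(C)C(C)(C)C)(C(C)C)CC1 | intermediate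
12 | (1R,4R)-4-[(tert-butyldimethylsilyl)oxy]-9-(4,4,5,5-tetramethyl-1,3,2-dioxaborolan-2-yl)dauca-5,8-diene | C1C(C)=C(B3OC(C)(C)C(C)(C)O3)C[C@@]2(C)CC[C@@](O[Si](C)(C)C(C)(C)C)(C(C)C)C2=C1 | intermediate
13 | (1R,4R)-6-boranyl-4-[(tert-butyldimethylsilyl)oxy]-9-(pinacolboryl)dauc-8-ene (drawn as the monoalkylborane, mixture at C5 and C6) | BC2CC(C)=C(B4OC(C)(C)C(C)(C)O4)C[C@@]3(C)CC[C@@](O[Si](C)(C)C(C)(C)C)(C(C)C)C23 | intermediate
14 | (1R,4R)-4-[(tert-butyldimethylsilyl)oxy]-6-hydroxydaucan-9-one (mixture at C5, C6 and C8) | OC2CC(C)C(=O)C[C@@]3(C)CC[C@@](O[Si](C)(C)C(C)(C)C)(C(C)C)C23 | intermediate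
15 | (1R,4R)-4-[(tert-butyldimethylsilyl)oxy]daucane-6,9-dione (mixture at C5 and C8) | O=C2CC(C)C(=O)C[C@@]3(C)CC[C@@](O[Si](C)(C)C(C)(C)C)(C(C)C)C23 | intermediate
16 | (1R,4R,5R)-4-[(tert-butyldimethylsilyl)oxy]dauc-7-ene-6,9-dione (5αH) | O=C2C=C(C)C(=O)C[C@@]3(C)CC[C@@](O[Si](C)(C)C(C)(C)C)(C(C)C)[C@H]23 | intermediate
17 | (1R,4R,5R)-4-hydroxydauc-7-ene-6,9-dione | O=C2C=C(C)C(=O)C[C@@]3(C)CC[C@@](O)(C(C)C)[C@H]23 | intermediate
18 | (1R,4R,5S,6S)-4,6-dihydroxydauc-7-en-9-one | O[C@H]2C=C(C)C(=O)C[C@@]3(C)CC[C@@](O)(C(C)C)[C@H]23 | intermediate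
19 | 4-acetoxy-3-methoxybenzoic acid | COc1cc(C(=O)O)ccc1OC(C)=O | starting material
20 | O-acylisourea from 19 and EDC | CCN=C(NCCCN(C)C)OC(=O)c1ccc(OC(C)=O)c(OC)c1 | intermediate
21 | (1R,4R,5S,6S)-4-hydroxy-9-oxodauc-7-en-6-yl 4-acetoxy-3-methoxybenzoate | COc1cc(C(=O)O[C@H]2C=C(C)C(=O)C[C@@]3(C)CC[C@@](O)(C(C)C)[C@H]23)ccc1OC(C)=O | intermediate
22 | (1R,4R,5S,6S,9R)-4,9-dihydroxydauc-7-en-6-yl 4-acetoxy-3-methoxybenzoate | COc1cc(C(=O)O[C@H]2C=C(C)[C@H](O)C[C@@]3(C)CC[C@@](O)(C(C)C)[C@H]23)ccc1OC(C)=O | intermediate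
23 | (1R,4R,5S,6S,9R)-4,9-dihydroxydauc-7-en-6-yl 4-hydroxy-3-methoxybenzoate (CNP0189996.3) | COc1cc(C(=O)O[C@H]2C=C(C)[C@H](O)C[C@@]3(C)CC[C@@](O)(C(C)C)[C@H]23)ccc1O | target

**Step count**

Total steps: 12. Longest linear sequence: 11 steps (steps 1–4 and 6–12, from 1); step 5 is a one-step side branch.

**Steps most likely to fail**

1. Step 6. Carbene transfer to the diene may be slow at the hindered carbene carbon (flanked by C4 and the C1 methyl), so that carbene dimerisation, ring closure of the diazoalkene to a 3H-pyrazole or C–H insertion take over. The carbene may also attack the boryl-substituted alkene, or facial selectivity in the cyclopropanation may be poor, which would carry over to C1. The fallback builds the same cyclopropane stepwise by known chemistry: C6–C8 is made first, C7 is inserted as a methylene unit, and the Cope step is run separately. From 5, Wittig olefination with 3-(triphenylphosphoranylidene)butan-2-one (toluene, 110 °C) should give dienone F1. Corey–Chaykovsky cyclopropanation of its enone double bond (Me3S(O)I, NaH, DMSO) should give cyclopropyl methyl ketone F2, and LDA then Me3SiCl the silyl enol ether F3. Heating in xylene at 140 °C, where the doubly allylic cyclopropane bond epimerises and the cis isomer rearranges, should give Cope product F4. K2CO3 in MeOH should give ketone F5, and BH3·THF then NaBO3·4H2O (hydroboration of C5=C6 together with reduction of the C9 ketone) diol F6. The conditions of step 8 take F6 to 16, where the route is rejoined.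

2. Step 8. The ring-fusion centre C5 is set only by equilibration and may fail to equilibrate or may settle on the cis-fused epimer; the silyloxy group may also be lost by β-elimination under the hot, enolising conditions. The fallback replaces equilibration by a stereospecific hydride shift. From 12, Bu4NF buffered with AcOH should give tertiary alcohol F7. Hydroxyl-directed epoxidation (VO(acac)2, t-BuOOH) should give 5β,6β-epoxide F8. A mild Lewis acid (Bi(OTf)3, CH2Cl2, −40 °C) should give C6 ketone F9 by Meinwald rearrangement, in which the α-hydrogen of C6 migrates to the α-face of C5 as the tertiary C5–O bond ionises; migration of a C4 substituent instead (semipinacol pathway) is the competing process to watch. NaBO3·4H2O should give 1,4-diketone F10, and 2-iodoxybenzoic acid in DMSO at 60 °C takes F10 to 17.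

3. Step 12. Hydride addition at C9 may show poor facial selectivity. The fallback uses reagent control in place of substrate control: from 21, Corey–Bakshi–Shibata reduction with the (S)-2-methyl-oxazaborolidine catalyst and catecholborane (toluene, −78 °C), for which the usual model predicts the 9R alcohol, should give 22, and K2CO3 in MeOH then gives 23. No new compound is involved.

**Further compounds**

F1 | step 6 | (3E)-4-{(5R)-5-[(tert-butyldimethylsilyl)oxy]-2-methyl-5-(propan-2-yl)cyclopent-1-en-1-yl}-3-methylbut-3-en-2-one | CC(=O)/C(C)=C/C1=C(C)CC[C@@]1(O[Si](C)(C)C(C)(C)C)C(C)C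
F2 | step 6 | 1-(2-{(5R)-5-[(tert-butyldimethylsilyl)oxy]-2-methyl-5-(propan-2-yl)cyclopent-1-en-1-yl}-1-methylcyclopropyl)ethan-1-one (mixture at the cyclopropane carbons) | CC(=O)C1(C)CC1C1=C(C)CC[C@@]1(O[Si](C)(C)C(C)(C)C)C(C)C
F3 | step 6 | trimethylsilyl enol ether of F2 | C=C(O[Si](C)(C)C)C1(C)CC1C1=C(C)CC[C@@]1(O[Si](C)(C)C(C)(C)C)C(C)C
F4 | step 6 | (1R,4R)-4-[(tert-butyldimethylsilyl)oxy]-9-[(trimethylsilyl)oxy]dauca-5,8-diene | C1C(C)=C(O[Si](C)(C)C)C[C@@]2(C)CC[C@@](O[Si](C)(C)C(C)(C)C)(C(C)C)C2=C1
F5 | step 6 | (1R,4R)-4-[(tert-butyldimethylsilyl)oxy]dauc-5-en-9-one (mixture at C8) | C1C(C)C(=O)C[C@@]2(C)CC[C@@](O[Si](C)(C)C(C)(C)C)(C(C)C)C2=C1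
F6 | step 6 | (1R,4R)-4-[(tert-butyldimethylsilyl)oxy]daucane-6,9-diol (mixture at C5, C6, C8 and C9) | OC2CC(C)C(O)C[C@@]3(C)CC[C@@](O[Si](C)(C)C(C)(C)C)(C(C)C)C23
F7 | step 8 | (1R,4R)-9-(4,4,5,5-tetramethyl-1,3,2-dioxaborolan-2-yl)dauca-5,8-dien-4-ol | C1C(C)=C(B3OC(C)(C)C(C)(C)O3)C[C@@]2(C)CC[C@@](O)(C(C)C)C2=C1
F8 | step 8 | 5β,6β-epoxide of F7 | C1C(C)=C(B3OC(C)(C)C(C)(C)O3)C[C@@]2(C)CC[C@@](O)(C(C)C)[C@]24O[C@H]14
F9 | step 8 | (1R,4R,5R)-4-hydroxy-9-(4,4,5,5-tetramethyl-1,3,2-dioxaborolan-2-yl)dauc-8-en-6-one (5αH) | O=C2CC(C)=C(B4OC(C)(C)C(C)(C)O4)C[C@@]3(C)CC[C@@](O)(C(C)C)[C@H]23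
F10 | step 8 | (1R,4R,5R)-4-hydroxydaucane-6,9-dione (5αH, mixture at C8) | O=C2CC(C)C(=O)C[C@@]3(C)CC[C@@](O)(C(C)C)[C@H]23
F0 | step 12 | none | none
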